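Atoms: C1=C2 vinyl, C3 quaternary, C4=C5, C6, C7, C8, ring C9–C14, then C15–C22 from C3. Everything rests on cutting the ring bond C9–C14. The key step exploits that the only ring carries gem-dimethyl C14, methyl-bearing C13 and methylidene C10 just as a cation–olefin cyclisation leaves them: a cyclase protonates C13 of the tetrasubstituted C13=C14 alkene, joins C14 to C9 and removes a C10-methyl proton, giving ring, both ring stereocentres (C9 chain and C13 methyl trans) and exocyclic alkene in one operation. Its precursor is achiral (E)-6,9,10-trimethylundeca-5,9-dien-2-one, geranylacetone with one extra terminal methyl. Catalyst-controlled steps then set C6, C21 and C3 convergently.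

Key step: step 6

Remark on the chemistry: the ring configuration required, (1S,3S) in ketone 13, is the mirror image of the chair fold through which known cyclase variants convert (E)-geranylacetone into (S)-γ-dihydroionone, so step 6 assumes a variant selected for that antipodal fold; the precursor is built as the single E isomer instead of being separated from an E/Z mixture, and the ligand enantiomers in steps 8, 14 and 17 are taken as those that deliver the stated configurations.

Step 1
Reactants: 1 2,3-dimethylbuta-1,3-diene
Product: 2 1-bromo-2,3-dimethylbut-2-ene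
Conditions: HBr (33 % in AcOH), 0 °C
Reagents that add atoms: hydrogen bromide, Br
Why: Electrophilic 1,4-hydrobromination of the conjugated diene under thermodynamic control should give the primary allylic bromide carrying the tetrasubstituted alkene, because the tertiary 1,2-adduct equilibrates to it through the common allyl cation.

Step 2
Reactants: 2 1-bromo-2,3-dimethylbut-2-ene; 3 propyne
Product: 5 5,6-dimethylhept-5-en-1-yne, via 1,3-dilithiopropyne 4 (not isolated)
Conditions: propyne, n-BuLi (2 equiv), TMEDA, THF/hexane, −78 → 0 °C; then 2, −78 °C → rt; H2O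
Reagents that add atoms: propyne (3), CC#C; n-butyllithium, [Li]CCCC (lithium only in 4)
Why: SN2 alkylation of the propargylic carbanion of the dilithiated propyne by the primary allylic bromide (SN2' attack would have to build a quaternary carbon) followed by protonation of the acetylide should give the terminal 1,5-enyne.

Step 3
Reactants: 5 5,6-dimethylhept-5-en-1-yne; 6 trimethylaluminium
Product: 8 (1E)-1-iodo-2,5,6-trimethylhepta-1,5-diene, via alkenylalane 7 (not isolated)
Conditions: Me3Al (2 equiv), Cp2ZrCl2 (0.2 equiv), CH2Cl2, rt; then I2, THF, −30 → 0 °C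
Reagents that add atoms: trimethylaluminium (6), C[Al](C)C (aluminium only in 7); iodine, [I][I]
Why: Negishi zirconium-catalysed carboalumination adds methyl and aluminium syn across the terminal alkyne with the metal on the terminal carbon, and iodinolysis with retention should give the E-trisubstituted alkenyl iodide, so the E geometry that the cyclase needs is built in and the remote tetrasubstituted alkene stays untouched.

Step 4
Reactants: 8 (1E)-1-iodo-2,5,6-trimethylhepta-1,5-diene; 9 2-(2-bromoethyl)-2-methyl-1,3-dioxolane
Product: 11 2-methyl-2-[(3E)-4,7,8-trimethylnona-3,7-dien-1-yl]-1,3-dioxolane, via Grignard reagent 10 (not isolated)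
Conditions: 9, Mg, THF, rt; then 8, PdCl2(dppf) (3 mol %), THF, rt
Reagents that add atoms: 2-(2-bromoethyl)-2-methyl-1,3-dioxolane (9), CC1(CCBr)OCCO1; magnesium, [Mg] (only in 10)
Why: Kumada cross-coupling (oxidative addition of the alkenyl iodide to zerovalent palladium, transmetalation, reductive elimination accelerated by the wide-bite-angle dppf ligand) should join the sp3 Grignard carbon to the alkenyl carbon with retention of the E geometry.

Step 5
Reactants: 11 2-methyl-2-[(3E)-4,7,8-trimethylnona-3,7-dien-1-yl]-1,3-dioxolane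
Product: 12 (5E)-6,9,10-trimethylundeca-5,9-dien-2-one
Conditions: PPTS, acetone/H2O, 50 °C
Reagents that add atoms: water, O
Why: Mild acid-catalysed ketal hydrolysis should free the methyl ketone without protonating the electron-rich alkenes.

Step 6
Reactants: 12 (5E)-6,9,10-trimethylundeca-5,9-dien-2-one
Product: 13 4-[(1S,3S)-2,2,3-trimethyl-6-methylidenecyclohexyl]butan-2-one (trans-dihydro-γ-irone)
Conditions: engineered squalene–hopene cyclase variant (Alicyclobacillus acidocaldarius enzyme, whole E. coli cells), citrate buffer pH 6.0, 2-hydroxypropyl-β-cyclodextrin, 30 °C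
Reagents that add atoms: none
Why: Proposed new method: the catalytic aspartic acid of the cyclase protonates C13 of the tetrasubstituted C13=C14 alkene, the tertiary C14 cation is captured by C9 of the E C9=C10 alkene in a chair-like fold, and the tertiary C10 cation loses a proton from its methyl group to leave the exocyclic alkene; the closest known reaction type is the monocyclisation of (E)-geranylacetone to γ-dihydroionone by engineered squalene–hopene cyclases, with the Brønsted-acid cyclisation of pseudoirone to irones as the non-enzymatic relative. The six-membered ring C9–C14 closes in a 6-endo-trig mode through the new C9–C14 bond. C13 is controlled by anti addition of the proton and of C9 across C13=C14 (new hydrogen equatorial, methyl axial), C9 by the E geometry of C9=C10 (chain equatorial), which together give the trans relationship, while the absolute sense (1S,3S) is imposed by the face of protonation and the fold that the active site enforces. The step needs protonation at C13 and not at C14, a concerted anti addition instead of a free cation, termination at the C10 methyl and not at C11 or at the ketone oxygen, and the antipodal fold named in the remark. The substrate secures the first three by its near identity with geranylacetone (same E alkene, same ketone anchor for hydrogen bonding, only tertiary cations on the path), whereas the fold must come from the choice of variant.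

Step 7
Reactants: 13 4-[(1S,3S)-2,2,3-trimethyl-6-methylidenecyclohexyl]butan-2-one; 14 triethyl phosphonoacetate
Product: 15 ethyl (2E)-3-methyl-5-[(1S,3S)-2,2,3-trimethyl-6-methylidenecyclohexyl]pent-2-enoate
Conditions: 14, NaH, THF, 0 → 60 °C; chromatography (removal of the 2Z isomer)
Reagents that add atoms: triethyl phosphonoacetate (14), CCOC(=O)CP(=O)(OCC)OCC
Why: Horner–Wadsworth–Emmons olefination of the methyl ketone with the stabilised phosphonate anion should favour the E-trisubstituted enoate, the minor Z isomer being removed on silica, and the base cannot reach the non-enolisable ring stereocentres.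

Step 8
Reactants: 15 ethyl (2E)-3-methyl-5-[(1S,3S)-2,2,3-trimethyl-6-methylidenecyclohexyl]pent-2-enoate
Product: 16 ethyl (3S)-3-methyl-5-[(1S,3S)-2,2,3-trimethyl-6-methylidenecyclohexyl]pentanoate
Conditions: Cu(OAc)2·H2O (cat.), (R)-DTBM-SEGPHOS (cat.), (EtO)2MeSiH, t-BuOH, toluene, 0 °C
Reagents that add atoms: none
Why: Asymmetric conjugate reduction by a chiral copper hydride delivers hydride to one enantiotopic face of the β-carbon of the geometrically pure E-enoate and so sets C6 of the target (3S in the ester) under ligand control, while the hindered, unactivated exocyclic alkene should not react.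

Step 9
Reactants: 16 ethyl (3S)-3-methyl-5-[(1S,3S)-2,2,3-trimethyl-6-methylidenecyclohexyl]pentanoate
Product: 17 (3S)-3-methyl-5-[(1S,3S)-2,2,3-trimethyl-6-methylidenecyclohexyl]pentanal
Conditions: i-Bu2AlH, CH2Cl2, −78 °C; Rochelle salt
Reagents that add atoms: none
Why: Partial ester reduction: at −78 °C the tetrahedral aluminium hemiacetal persists until hydrolytic work-up, so the reduction should stop at the aldehyde, whose β-stereocentre cannot epimerise.

Step 10
Reactants: 17 (3S)-3-methyl-5-[(1S,3S)-2,2,3-trimethyl-6-methylidenecyclohexyl]pentanal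
Product: 19 (1S,3S)-2,2,3-trimethyl-6-methylidene-1-[(3S)-3-methylpent-4-yn-1-yl]cyclohexane, via enol nonaflate 18 (not isolated)
Conditions: C4F9SO2F, phosphazene base P2-Et, DMF, −30 °C → rt
Reagents that add atoms: nonafluorobutanesulfonyl fluoride, FC(F)(F)C(F)(F)C(F)(F)C(F)(F)S(=O)(=O)F (atoms only in 18)
Why: One-pot enol sulfonylation and base-induced elimination (O-sulfonylation of the aldehyde enolate, then loss of nonaflate from the alkenyl nonaflate) should turn the CH2–CHO unit into a terminal alkyne without change of carbon count, and only C5 is enolisable so C6 is not touched.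

Step 11
Reactants: 20 (2E,6E)-farnesol
Product: 21 tert-butyl(dimethyl){[(2E,6E)-3,7,11-trimethyldodeca-2,6,10-trien-1-yl]oxy}silane
Conditions: TBSCl, imidazole, CH2Cl2, 0 °C → rt
Reagents that add atoms: tert-butyldimethylsilyl chloride, CC(C)(C)[Si](C)(C)Cl
Why: Imidazole-mediated silylation of the primary allylic alcohol should protect C1 against the oxidant of step 12 and the Grignard reagent of step 14.

Step 12
Reactants: 21 tert-butyl(dimethyl){[(2E,6E)-3,7,11-trimethyldodeca-2,6,10-trien-1-yl]oxy}silane
Product: 22 (2E,6E,10E)-12-{[tert-butyl(dimethyl)silyl]oxy}-2,6,10-trimethyldodeca-2,6,10-trien-1-ol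
Conditions: SeO2 (cat.), t-BuOOH, salicylic acid (cat.), CH2Cl2, 0 °C → rt
Reagents that add atoms: selenium dioxide, O=[Se]=O (catalytic oxygen carrier); tert-butyl hydroperoxide, CC(C)(C)OO (stoichiometric oxygen source)
Why: Riley allylic oxidation (ene reaction of SeO2 at the terminal, most electron-rich trisubstituted alkene, then [2,3]-sigmatropic shift) should hydroxylate the E-methyl group of the chain end selectively and give the 10E-allylic alcohol.

Step 13
Reactants: 22 (2E,6E,10E)-12-{[tert-butyl(dimethyl)silyl]oxy}-2,6,10-trimethyldodeca-2,6,10-trien-1-ol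
Product: 24 tert-butyl{[(2E,6E,10E)-12-chloro-3,7,11-trimethyldodeca-2,6,10-trien-1-yl]oxy}dimethylsilane, via allylic mesylate 23 (not isolated)
Conditions: MsCl, LiCl, 2,4,6-collidine, DMF, 0 °C
Reagents that add atoms: lithium chloride, [Li+].[Cl-]; methanesulfonyl chloride, CS(=O)(=O)Cl (atoms only in 23)
Why: Collington–Meyers chlorination (mesylation in the flask, then SN2 displacement by chloride) should give the primary allylic chloride without allylic transposition or loss of alkene geometry.

Step 14
Reactants: 24 tert-butyl{[(2E,6E,10E)-12-chloro-3,7,11-trimethyldodeca-2,6,10-trien-1-yl]oxy}dimethylsilane; 25 methylmagnesium bromide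
Product: 26 tert-butyl(dimethyl){[(2E,6E,10R)-3,7,10,11-tetramethyldodeca-2,6,11-trien-1-yl]oxy}silane
Conditions: MeMgBr (slow addition), CuBr·SMe2 (cat.), chiral phosphoramidite (BINOL/bis(1-arylethyl)amine type, cat.), CH2Cl2, −78 °C
Reagents that add atoms: methylmagnesium bromide (25), C[Mg]Br
Why: Copper-catalysed asymmetric allylic alkylation of the 2-methyl-substituted allylic chloride: the chiral phosphoramidite–copper methyl species attacks the γ-carbon anti-SN2', which places methyl on one face of C10 (10R, C21 of the target, set by the ligand) and moves the alkene to the chain terminus, the silyl ether being inert.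

Step 15
Reactants: 26 tert-butyl(dimethyl){[(2E,6E,10R)-3,7,10,11-tetramethyldodeca-2,6,11-trien-1-yl]oxy}silane
Product: 27 (2E,6E,10R)-3,7,10,11-tetramethyldodeca-2,6,11-trien-1-ol
Conditions: TBAF, THF, 0 °C → rt
Reagents that add atoms: none
Why: Fluoride-induced desilylation, driven by the strong Si–F bond, should free the allylic alcohol under conditions that leave the skipped triene alone.

Step 16
Reactants: 27 (2E,6E,10R)-3,7,10,11-tetramethyldodeca-2,6,11-trien-1-ol
Product: 28 diethyl (2E,6E,10R)-3,7,10,11-tetramethyldodeca-2,6,11-trien-1-yl phosphate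
Conditions: (EtO)2P(O)Cl, Et3N, DMAP (cat.), CH2Cl2, 0 °C
Reagents that add atoms: diethyl chlorophosphate, CCOP(=O)(Cl)OCC
Why: Phosphorylation of the primary allylic alcohol under nucleophilic catalysis should install the phosphate leaving group that the copper-catalysed substitution of step 17 requires.

Step 17
Reactants: 19 (1S,3S)-2,2,3-trimethyl-6-methylidene-1-[(3S)-3-methylpent-4-yn-1-yl]cyclohexane; 28 diethyl (2E,6E,10R)-3,7,10,11-tetramethyldodeca-2,6,11-trien-1-yl phosphate
Product: 30 (1S,3S)-1-[(3S,4E,6S,9E,13R)-6-ethenyl-3,6,10,13,14-pentamethylpentadeca-4,9,14-trien-1-yl]-2,2,3-trimethyl-6-methylidenecyclohexane (target), via alkenylaluminium 29 (not isolated)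
Conditions: i-Bu2AlH, hexane, 55 °C; then 28, CuCl2·2H2O (cat.), [Ag(L*)]2 (cat., L* = chiral sulfonate-bearing N-heterocyclic carbene), THF, −15 °C
Reagents that add atoms: diisobutylaluminium hydride, CC(C)C[AlH]CC(C)C (atoms only in 29)
Why: Syn hydroalumination of the terminal alkyne gives the E-alkenylaluminium, and carbene–copper-catalysed enantioselective SN2' allylic substitution on the E-trisubstituted allylic phosphate transfers the alkenyl group with retention to the γ-carbon, which should create quaternary C3 (S, set by the catalyst's choice of alkene face), the C1=C2 vinyl group and the E C4=C5 alkene in one operation.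

Compound list
1 | 2,3-dimethylbuta-1,3-diene | C=C(C)C(C)=C | starting material
2 | 1-bromo-2,3-dimethylbut-2-ene | BrCC(C)=C(C)C | intermediate
3 | propyne | CC#C | starting material
4 | 1,3-dilithiopropyne | [Li]CC#C[Li] | intermediate (not isolated)
5 | 5,6-dimethylhept-5-en-1-yne | C#CCCC(C)=C(C)C | intermediate
6 | trimethylaluminium | C[Al](C)C | starting material
7 | dimethyl[(1E)-2,5,6-trimethylhepta-1,5-dien-1-yl]aluminium | C[Al](C)/C=C(\C)CCC(C)=C(C)C | intermediate (not isolated)
8 | (1E)-1-iodo-2,5,6-trimethylhepta-1,5-diene | I/C=C(\C)CCC(C)=C(C)C | intermediate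
9 | 2-(2-bromoethyl)-2-methyl-1,3-dioxolane | CC1(CCBr)OCCO1 | starting material
10 | [2-(2-methyl-1,3-dioxolan-2-yl)ethyl]magnesium bromide | CC1(CC[Mg]Br)OCCO1 | intermediate (not isolated)
11 | 2-methyl-2-[(3E)-4,7,8-trimethylnona-3,7-dien-1-yl]-1,3-dioxolane | CC1(CC/C=C(\C)CCC(C)=C(C)C)OCCO1 | intermediate
12 | (5E)-6,9,10-trimethylundeca-5,9-dien-2-one | CC(=O)CC/C=C(\C)CCC(C)=C(C)C | intermediate
13 | 4-[(1S,3S)-2,2,3-trimethyl-6-methylidenecyclohexyl]butan-2-one | CC(=O)CC[C@H]1C(=C)CC[C@H](C)C1(C)C | intermediate
14 | triethyl phosphonoacetate | CCOC(=O)CP(=O)(OCC)OCC | starting material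
15 | ethyl (2E)-3-methyl-5-[(1S,3S)-2,2,3-trimethyl-6-methylidenecyclohexyl]pent-2-enoate | CCOC(=O)/C=C(\C)CC[C@H]1C(=C)CC[C@H](C)C1(C)C | intermediate
16 | ethyl (3S)-3-methyl-5-[(1S,3S)-2,2,3-trimethyl-6-methylidenecyclohexyl]pentanoate | CCOC(=O)C[C@@H](C)CC[C@H]1C(=C)CC[C@H](C)C1(C)C | intermediate
17 | (3S)-3-methyl-5-[(1S,3S)-2,2,3-trimethyl-6-methylidenecyclohexyl]pentanal | O=CC[C@@H](C)CC[C@H]1C(=C)CC[C@H](C)C1(C)C | intermediate
18 | (3S)-3-methyl-5-[(1S,3S)-2,2,3-trimethyl-6-methylidenecyclohexyl]pent-1-en-1-yl nonafluorobutane-1-sulfonate (E/Z mixture) | FC(F)(F)C(F)(F)C(F)(F)C(F)(F)S(=O)(=O)OC=C[C@@H](C)CC[C@H]1C(=C)CC[C@H](C)C1(C)C | intermediate (not isolated)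
19 | (1S,3S)-2,2,3-trimethyl-6-methylidene-1-[(3S)-3-methylpent-4-yn-1-yl]cyclohexane | C#C[C@@H](C)CC[C@H]1C(=C)CC[C@H](C)C1(C)C | intermediate
20 | (2E,6E)-farnesol, (2E,6E)-3,7,11-trimethyldodeca-2,6,10-trien-1-ol | OC/C=C(\C)CC/C=C(\C)CCC=C(C)C | starting material
21 | tert-butyl(dimethyl){[(2E,6E)-3,7,11-trimethyldodeca-2,6,10-trien-1-yl]oxy}silane | CC(C)(C)[Si](C)(C)OC/C=C(\C)CC/C=C(\C)CCC=C(C)C | intermediate
22 | (2E,6E,10E)-12-{[tert-butyl(dimethyl)silyl]oxy}-2,6,10-trimethyldodeca-2,6,10-trien-1-ol | CC(C)(C)[Si](C)(C)OC/C=C(\C)CC/C=C(\C)CC/C=C(\C)CO | intermediate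
23 | (2E,6E,10E)-12-{[tert-butyl(dimethyl)silyl]oxy}-2,6,10-trimethyldodeca-2,6,10-trien-1-yl methanesulfonate | CC(C)(C)[Si](C)(C)OC/C=C(\C)CC/C=C(\C)CC/C=C(\C)COS(C)(=O)=O | intermediate (not isolated)
24 | tert-butyl{[(2E,6E,10E)-12-chloro-3,7,11-trimethyldodeca-2,6,10-trien-1-yl]oxy}dimethylsilane | CC(C)(C)[Si](C)(C)OC/C=C(\C)CC/C=C(\C)CC/C=C(\C)CCl | intermediate
25 | methylmagnesium bromide | C[Mg]Br | starting material
26 | tert-butyl(dimethyl){[(2E,6E,10R)-3,7,10,11-tetramethyldodeca-2,6,11-trien-1-yl]oxy}silane | CC(C)(C)[Si](C)(C)OC/C=C(\C)CC/C=C(\C)CC[C@@H](C)C(=C)C | intermediate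
27 | (2E,6E,10R)-3,7,10,11-tetramethyldodeca-2,6,11-trien-1-ol | OC/C=C(\C)CC/C=C(\C)CC[C@@H](C)C(=C)C | intermediate
28 | diethyl (2E,6E,10R)-3,7,10,11-tetramethyldodeca-2,6,11-trien-1-yl phosphate | CCOP(=O)(OCC)OC/C=C(\C)CC/C=C(\C)CC[C@@H](C)C(=C)C | intermediate
29 | bis(2-methylpropyl){(1E,3S)-3-methyl-5-[(1S,3S)-2,2,3-trimethyl-6-methylidenecyclohexyl]pent-1-en-1-yl}aluminium | CC(C)C[Al](CC(C)C)/C=C/[C@@H](C)CC[C@H]1C(=C)CC[C@H](C)C1(C)C | intermediate (not isolated)
30 | (1S,3S)-1-[(3S,4E,6S,9E,13R)-6-ethenyl-3,6,10,13,14-pentamethylpentadeca-4,9,14-trien-1-yl]-2,2,3-trimethyl-6-methylidenecyclohexane | C=C[C@@](C)(/C=C/[C@@H](C)CC[C@H]1C(=C)CC[C@H](C)C1(C)C)CC/C=C(\C)CC[C@@H](C)C(=C)C | target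

Total step count: 17 (steps 1–10 for the ring-bearing alkyne, steps 11–16 for the allylic phosphate, step 17 for their union).
Longest linear sequence: 11 steps (steps 1–10, then step 17).

Steps most likely to fail

Step 6 (proposed new method). The enzyme may fold the substrate in the sense known for geranylacetone and so deliver the mirror-image ring. Protonation of the tetrasubstituted alkene may be slow or stepwise, which would erode the trans relationship. The C10 cation may also be quenched at C11 or by the ketone oxygen instead of at the methyl group. The fallback uses known carbonyl chemistry, sets out from 9 through its Grignard reagent 10 and comes back at 13. Commercial 4,4-dimethylcyclohexa-2,5-dien-1-one F1 is desymmetrised by copper-catalysed enantioselective conjugate addition of Me2Zn (Cu(OTf)2, chiral phosphoramidite) to give (5S)-4,4,5-trimethylcyclohex-2-en-1-one F2, which fixes the future C13. The organocopper reagent made from 10 (CuBr·SMe2, Me3SiCl, THF, −78 °C) should add to C3 of F2 anti to the C5 methyl group (axial attack on the half-chair, the usual trans-3,5 outcome), fixing the future C9 at a carbon that cannot epimerise. The enolate equivalent is trapped with Eschenmoser's salt as the Mannich base F3, and quaternisation with iodomethane followed by elimination gives the 2-methylidene ketone F4. Luche reduction (NaBH4, CeCl3·7H2O) gives the allylic alcohol F5, and methyl chloroformate gives the methyl carbonate F6. Palladium-catalysed formate reduction (Pd(OAc)2, n-Bu3P, HCO2NH4) delivers hydride to the ring terminus of the allyl complex and so leaves the exocyclic alkene in the ketal F7. PPTS in wet acetone then releases 13.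

Step 17. Facial discrimination at C3 by the carbene–copper catalyst may be incomplete, or direct SN2 attack and isobutyl transfer may compete; the resulting C3 epimer of a hydrocarbon could not be removed. The fallback forms the C3–C4 bond by carbonyl allylation and the alkene by elimination; it sets out from 17 and 27 and comes back at 30. Alcohol 27 is converted into the pinacol allylboronate F8 (B2pin2, [Pd(MeCN)4](BF4)2, DMSO/MeOH). Chiral phosphoric acid-catalysed allylboration of aldehyde 17 with this E-γ,γ-disubstituted boronate through a chair transition state should give the homoallylic alcohol F9, with quaternary C3 set (S) by the catalyst and a C4 carbinol (R) of no lasting consequence; its diastereomers are more likely to separate than hydrocarbons. The alcohol is converted into the S-methyl xanthate F10 (NaH, CS2, iodomethane), and Chugaev syn-elimination, for which only the C5 hydrogens are available, should give the E C4=C5 alkene of 30.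

Step 14. With the small methyl Grignard reagent on a 2-methyl-substituted allylic chloride, the SN2' to SN2 ratio or the facial selectivity at C10 may be insufficient, and the C21 epimer would be carried to the end. The fallback replaces catalytic alkylation by epoxide chemistry; it sets out from 22 and comes back at 26. Sharpless asymmetric epoxidation of 22 (Ti(OiPr)4, L-(+)-diethyl tartrate, t-BuOOH) should give the (2S,3S)-epoxy alcohol F11. Me2CuLi opens it at the secondary C3 with inversion (C2 is fully substituted) to give the (2R,3R)-1,2-diol F12, which already carries the C10 methyl group in the R configuration. Thiocarbonyldiimidazole gives the cyclic thionocarbonate F13, and Corey–Winter olefination (P(OMe)3, heat) removes both oxygens to leave the 1,1-disubstituted alkene of 26.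

Further compounds
F1 | step 6 | 4,4-dimethylcyclohexa-2,5-dien-1-one | CC1(C)C=CC(=O)C=C1
F2 | step 6 | (5S)-4,4,5-trimethylcyclohex-2-en-1-one | O=C1C=CC(C)(C)[C@@H](C)C1
F3 | step 6 | (3S,5S)-2-[(dimethylamino)methyl]-4,4,5-trimethyl-3-[2-(2-methyl-1,3-dioxolan-2-yl)ethyl]cyclohexan-1-one (C2 epimers) | CC1(CC[C@H]2C(CN(C)C)C(=O)C[C@H](C)C2(C)C)OCCO1
F4 | step 6 | (3R,5S)-4,4,5-trimethyl-2-methylidene-3-[2-(2-methyl-1,3-dioxolan-2-yl)ethyl]cyclohexan-1-one | CC1(CC[C@H]2C(=C)C(=O)C[C@H](C)C2(C)C)OCCO1
F5 | step 6 | (3R,5S)-4,4,5-trimethyl-2-methylidene-3-[2-(2-methyl-1,3-dioxolan-2-yl)ethyl]cyclohexan-1-ol (C1 epimers) | CC1(CC[C@H]2C(=C)C(O)C[C@H](C)C2(C)C)OCCO1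
F6 | step 6 | methyl (3R,5S)-4,4,5-trimethyl-2-methylidene-3-[2-(2-methyl-1,3-dioxolan-2-yl)ethyl]cyclohexyl carbonate (C1 epimers) | CC1(CC[C@H]2C(=C)C(OC(=O)OC)C[C@H](C)C2(C)C)OCCO1
F7 | step 6 | 2-methyl-2-{2-[(1S,3S)-2,2,3-trimethyl-6-methylidenecyclohexyl]ethyl}-1,3-dioxolane | CC1(CC[C@H]2C(=C)CC[C@H](C)C2(C)C)OCCO1
F8 | step 17 | 4,4,5,5-tetramethyl-2-[(2E,6E,10R)-3,7,10,11-tetramethyldodeca-2,6,11-trien-1-yl]-1,3,2-dioxaborolane | CC1(C)OB(C/C=C(\C)CC/C=C(\C)CC[C@@H](C)C(=C)C)OC1(C)C
F9 | step 17 | 4,5-dihydro-4-hydroxy derivative of 30 with C3 S and C4 R (target numbering), the homoallylic alcohol | C=C[C@@](C)([C@H](O)C[C@@H](C)CC[C@H]1C(=C)CC[C@H](C)C1(C)C)CC/C=C(\C)CC[C@@H](C)C(=C)C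
F10 | step 17 | O-alkyl S-methyl dithiocarbonate (xanthate) of F9 | C=C[C@@](C)([C@H](OC(=S)SC)C[C@@H](C)CC[C@H]1C(=C)CC[C@H](C)C1(C)C)CC/C=C(\C)CC[C@@H](C)C(=C)C
F11 | step 14 | [(2S,3S)-3-[(3E,7E)-9-{[tert-butyl(dimethyl)silyl]oxy}-3,7-dimethylnona-3,7-dien-1-yl]-2-methyloxiran-2-yl]methanol | CC(C)(C)[Si](C)(C)OC/C=C(\C)CC/C=C(\C)CC[C@@H]1O[C@@]1(C)CO
F12 | step 14 | (2R,3R,6E,10E)-12-{[tert-butyl(dimethyl)silyl]oxy}-2,3,6,10-tetramethyldodeca-6,10-diene-1,2-diol | CC(C)(C)[Si](C)(C)OC/C=C(\C)CC/C=C(\C)CC[C@@H](C)[C@@](C)(O)CO
F13 | step 14 | (4R)-4-[(2R,5E,9E)-11-{[tert-butyl(dimethyl)silyl]oxy}-5,9-dimethylundeca-5,9-dien-2-yl]-4-methyl-1,3-dioxolane-2-thione | CC(C)(C)[Si](C)(C)OC/C=C(\C)CC/C=C(\C)CC[C@@H](C)[C@]1(C)COC(=S)O1
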